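**Two twins.** The gamma run holds 0.250 M more product at the start than the epsilon run, and its other charges are the same. So I reckon the gamma share from what the epsilon run did.

| flask | starting material | coupling partner | catalyst | product | time |
|---|---|---|---|---|---|
| epsilon | 0.500 M | 0.750 M | 0.0500 M |  |  |
| theta | 0.200 M | 0.450 M | 0.0500 M |  |  |
| eta | 0.500 M | 2.20 M | 0.0500 M |  |  |
| beta | 0.500 M | 0.750 M | 0.100 M |  |  |
| gamma | 0.500 M | 0.750 M | 0.0500 M | 0.250 M | 6.0 min |

| epsilon run: time / min | epsilon run: [product] / M | theta run: time / min | theta run: [product] / M | eta run: time / min | eta run: [product] / M | beta run: time / min | beta run: [product] / M |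
|---|---|---|---|---|---|---|---|
| 1.2 | 0.0481 | 1.2 | 0.0196 | 1.2 | 0.0748 | 1.2 | 0.0896 |
| 2.4 | 0.0910 | 2.4 | 0.0381 | 2.4 | 0.1455 | 2.4 | 0.1649 |
| 3.6 | 0.1316 | 3.6 | 0.0500 | 3.6 | 0.2077 | 3.6 | 0.2232 |
| 4.8 | 0.1688 | 4.8 | 0.0627 | 4.8 | 0.2584 | 4.8 | 0.2690 |
| 6.0 | 0.2019 | 6.0 | 0.0792 | 6.0 | 0.3014 | 6.0 | 0.3095 |

(readings scatter by 0.002 M)

- Overall: starting material + coupling partner -> product, with catalyst as catalyst.
- Constant volume, constant temperature.
- Bound and free are read together.
- "The second partner" is coupling partner.
- An order is taken over about fifteen percent of the charge, up and down.
- A share of product counts the product that was charged too.

1. the power of [coupling partner] that the first rate follows, about the charge of the epsilon run; measure it at two percent of starting material made into product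
2. the power of [starting material] that the first rate follows, about the charge of the epsilon run; measure it at two percent of starting material made into product (one fixed amount of product, the same in the runs compared)
3. the theta run starts with 0.300 M less of starting material and of coupling partner than the epsilon run, and with no product. Compared where both hold the same amount of starting material, once fifteen percent of what the theta run was charged with has turned into product, is the theta run faster, slower or alike (within a tenth)?
4. product in the gamma run at 6.0 min, as a share of the starting material charged

**Outer bracket.** Starting material is the limiting reagent in the gamma run, where less of it is charged than of coupling partner. Its share therefore lies between 50.0 %, with nothing formed, and 150 %, with the charge fully turned.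

**Inner bracket.** The epsilon run slows at each step, from a mean rate of 0.0401 M min⁻¹ over the first interval to 0.0276 M min⁻¹ over the last. Holding each rate for 6.0 min gives a gamma share of 98.1 % from above and 83.1 % from below. These bounds hold if charged product leaves the rate alone, and that needs a test.

**Product test.** The theta run and the beta run have the same excess of coupling partner over starting material, 0.250 M. I define the product ratio m as the rate with little product over the rate with much product, per unit of catalyst, at nearly the same starting material. The first theta interval gives 0.0163 M min⁻¹. The last beta interval, holding 0.2690 M to 0.3095 M of product, gives 0.0337 M min⁻¹. The beta run has twice the catalyst, and its first reading is 1.86 times that of the epsilon run, so I scale by the charge. Then m = 0.968, with a scatter of about 0.124.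

**My reckoning.** With m near one, the gamma run should copy the epsilon run. The shortest route is to take the gain g, the product the epsilon run has made by 6.0 min, which is 0.202 M. Adding the charged product gives 90.4 %, and I expect the theta run and the epsilon run to be alike.

**The forecast.** It gives 0.55 and 0.6 for the orders, alike for the comparison, and 89.5 % for the share, on the ground that “product shows no clear inhibition”. Its share is inside the inner bracket and below mine.

**The flask.** It gives orders of 0.54 and 0.65, the answer alike, and a share of 89.8 %, which is also inside the bracket.

    catalyst + starting material ⇌ catalyst-substrate complex, settled at all times (1.630 M⁻¹)
    catalyst-substrate complex + coupling partner → product + catalyst (7.980 M⁻¹ min⁻¹)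
    2 coupling partner ⇌ idle reagent dimer, settled at all times (2.890 M⁻¹)
    catalyst + coupling partner ⇌ idle catalyst-reagent complex, settled at all times (1.070 M⁻¹)

**Same gain.** The gamma run makes 0.199 M, which is 0.00300 M short of g, against a scatter of 0.002 M on one reading. That fits m = 0.968. The theta run is the second case for m: its rate over that of the epsilon run, at equal starting material, is 1.0. The gain itself stays modest because coupling partner binds into idle reagent dimer: the gamma run, with that binding taken away, reaches 113 %.

The earlier runs and the new flask are calculated with made-up constants, and the scatter is random.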